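Labdane numbering is used throughout. Ring A is C1–C5 plus C10 (C4 gem-dimethyl) and ring B is C5–C10. C6 bears the O-tigloyl group, C8 the carboxyl carbon C17, C9 the chain C11–C12 to the butenolide C13–C16, and C10 the methyl C20.
Enabling feature: C5, C10 and C9 (and a transient centre at C8) all sit on the ring B bonds C5–C10 and C8–C9, which flank C6 and C7. Moving the C7=C8 alkene to C6=C7 and removing O6 leaves a cyclohexene whose diene part (C5–C8) and dienophile part (C9=C10) are already linked by C1–C4.
Retrosynthetic cuts in order: C17 acid to aldehyde; O6–acyl; C6–OH/C7=C8 back to a 6α,7α-epoxide and then the C6=C7 alkene; C12–C13; C11=C12; then C5–C10 and C8–C9 together; in the chain C9–C11, C10–C20, C5=C6 and C3–C4.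
Forward: a (2E,8E,10E)-trienal is built linearly in seven steps, and one intramolecular Diels–Alder reaction closes rings A and B at once. The butenolide is attached as a ready-made ring, and ring B is then oxidised, acylated and taken to the acid.
Stereochemistry: alkene geometry (olefination for the diene, syn-carbometalation for the enal) plus an endo transition state relate C5, C8, C9 and C10. A chiral boron Lewis acid chooses the enantioface, and C6 follows from α-face epoxidation of the rigid octalin.

Key step: step 8

Assumption: the sense of induction in the key step is assigned from the accepted binding model of N-protonated prolinol oxazaborolidines. Both antipodes of the catalyst precursor are sold, so a first run on the trienal can correct the assignment without changing the route.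
Assumption: the silylated chloropentyne, the phosphonocrotonate, the bromobutenolide and the acid chloride are bought.

Step 1
Reactants: 1 isobutyronitrile; 2 (5-chloropent-1-yn-1-yl)trimethylsilane
Product: 4 2,2-dimethylhept-6-ynenitrile, via C-silylated alkynyl nitrile 3 (not isolated)
Conditions: LiN(i-Pr)2, THF, −78 °C; 2, DMPU, −78 °C → rt; then MeOH, K2CO3, rt
Reagents that add atoms: none
Why: SN2 alkylation of a metalated nitrile, in which the small and strongly nucleophilic lithio-isobutyronitrile displaces the primary chloride and creates the C4 quaternary carbon, the C-silyl cap keeps the alkyne proton from quenching the anion, and base-catalysed methanolysis then frees the terminal alkyne in the same flask.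

Step 2
Reactants: 4 2,2-dimethylhept-6-ynenitrile
Product: 5 2,2-dimethylhept-6-ynal
Conditions: i-Bu2AlH, CH2Cl2, −78 °C; 1 M HCl, 0 °C
Reagents that add atoms: water, O
Why: Partial reduction of a nitrile with i-Bu2AlH stops at the N-aluminated aldimine, which the acidic work-up hydrolyses to the neopentyl aldehyde, while the terminal alkyne is not hydroaluminated at this temperature.

Step 3
Reactants: 5 2,2-dimethylhept-6-ynal; 6 triethyl 4-phosphonocrotonate
Product: 7 ethyl (2E,4E)-6,6-dimethylundeca-2,4-dien-10-ynoate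
Conditions: 6, LiN(SiMe3)2, THF, −78 °C; 5, −78 → 0 °C
Reagents that add atoms: none
Why: Vinylogous Horner–Wadsworth–Emmons olefination, in which the stabilised phosphonate anion reacts through the carbon next to phosphorus, the hindered non-enolisable aldehyde gives the new C5=C6 alkene as the (E) isomer, and the crotonate alkene keeps its (E) geometry.

Step 4
Reactants: 7 ethyl (2E,4E)-6,6-dimethylundeca-2,4-dien-10-ynoate
Product: 8 (2E,4E)-6,6-dimethylundeca-2,4-dien-10-yn-1-ol
Conditions: i-Bu2AlH (2.2 equiv), CH2Cl2, −78 °C; aq. potassium sodium tartrate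
Reagents that add atoms: none
Why: 1,2-Reduction of a conjugated ester with i-Bu2AlH gives the dienol without touching the diene or the alkyne.

Step 5
Reactants: 8 (2E,4E)-6,6-dimethylundeca-2,4-dien-10-yn-1-ol
Product: 9 tert-butyl{[(2E,4E)-6,6-dimethylundeca-2,4-dien-10-yn-1-yl]oxy}dimethylsilane
Conditions: TBSCl, imidazole, CH2Cl2, rt
Reagents that add atoms: tert-butyldimethylsilyl chloride, CC(C)(C)[Si](C)(C)Cl
Why: Imidazole-promoted silylation masks the C17 hydroxyl as a bulky, weakly Lewis-basic ether that should survive the aluminium and boron Lewis acids to come.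

Step 6
Reactants: 9 tert-butyl{[(2E,4E)-6,6-dimethylundeca-2,4-dien-10-yn-1-yl]oxy}dimethylsilane
Product: 12 (2E,8E,10E)-12-[(tert-butyldimethylsilyl)oxy]-3,7,7-trimethyldodeca-2,8,10-trien-1-ol, via alkenyldimethylalane 10 (not isolated), via lithium alkenylalanate 11 (not isolated)
Conditions: Me3Al (2.5 equiv), Cp2ZrCl2 (0.25 equiv), CH2Cl2, 0 °C → rt; evaporate, hexane; n-BuLi, 0 °C; (CH2O)n, THF, rt
Reagents that add atoms: trimethylaluminium, C[Al](C)C; paraformaldehyde (as formaldehyde), C=O
Why: Negishi carboalumination adds CH3 (C20) and aluminium syn across the terminal alkyne with aluminium on the terminal carbon, and hydroxymethylation of the derived alanate with retention fixes the (E)-trisubstituted C9=C10 alkene on which the C9/C10 relationship of the cycloadduct depends.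

Step 7
Reactants: 12 (2E,8E,10E)-12-[(tert-butyldimethylsilyl)oxy]-3,7,7-trimethyldodeca-2,8,10-trien-1-ol
Product: 13 (2E,8E,10E)-12-[(tert-butyldimethylsilyl)oxy]-3,7,7-trimethyldodeca-2,8,10-trienal
Conditions: MnO2, CH2Cl2, rt
Reagents that add atoms: none
Why: Allylic oxidation with MnO2 is neutral and heterogeneous and should give the enal without E/Z exchange.

Step 8
Reactants: 13 (2E,8E,10E)-12-[(tert-butyldimethylsilyl)oxy]-3,7,7-trimethyldodeca-2,8,10-trienal
Product: 14 (1S,2S,4aS,8aS)-2-{[(tert-butyldimethylsilyl)oxy]methyl}-5,5,8a-trimethyl-1,2,4a,5,6,7,8,8a-octahydronaphthalene-1-carbaldehyde (trans-fused C6=C7 octalin; 5α-H; 10β-CH3; 9β-CHO; 8β-CH2OTBS)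
Conditions: (R)-3,3-diphenyl-1-(2-methylphenyl)tetrahydro-1H,3H-pyrrolo[1,2-c][1,3,2]oxazaborole (20 mol %), (CF3SO2)2NH (17 mol %), CH2Cl2, −40 → 0 °C
Reagents that add atoms: none
Why: Proposed new method: the cationic boron Lewis acid binds the formyl oxygen of 13 on the lone pair next to the formyl hydrogen, lowers the enal LUMO, and the tethered (E,E)-diene then adds in a concerted, asynchronous [4+2] in which C5–C10 runs ahead of C8–C9; the closest known reaction type is the oxazaborolidinium-catalysed intramolecular or transannular Diels–Alder reaction of 2,8,10-trienals and macrocyclic trienoates, not yet shown for an open-chain β,β-disubstituted enal that creates a quaternary carbon. Ring A (C1–C5, C10) closes when C5–C10 forms across the four-carbon tether C1–C4 held in a chair-like fold, and ring B (C5–C10) is the new cyclohexene completed by C8–C9. Suprafacial addition to the (E)-enal keeps C11 cis to C20 (C9 against C10), the (E,E)-diene places C4 and C17 cis on ring B (C8 against C5), and the endo position of the complexed formyl group, tether anti, ties the two pairs together as the trans fusion with 5α-H and 10β-CH3. The absolute sense comes from the catalyst, whose bound s-trans enal is held by a formyl C–H···O contact over one phenyl ring of the (R)-prolinol backbone, which leaves only the Si face of C9 open to the diene. The step needs endo over exo addition, one enantioface and an enal geometry that does not drift: complexation strengthens the endo preference, the methyl group cis to the formyl group enforces the s-trans conformer, the C4 gem-dimethyl group favours the folded chain, and a Lewis acid, unlike a secondary amine salt, offers no dienamine path for E/Z exchange of a β-methyl enal.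

Step 9
Reactants: 14 octalin aldehyde
Product: 15 17-[(tert-butyldimethylsilyl)oxy]-13,14,15,16-tetranorlabda-6,11-diene (5α-H; 8α-H; 9α-H; 10β-CH3)
Conditions: Ph3PCH3Br, KN(SiMe3)2, THF, 0 °C; 14, −78 → 0 °C
Reagents that add atoms: methyltriphenylphosphonium bromide, [Br-].C[P+](c1ccccc1)(c1ccccc1)c1ccccc1
Why: Wittig methylenation, in which the preformed unstabilised ylide should add to the hindered formyl group faster than it enolises it at low temperature, so that C12 is added without loss of the C9 configuration.

Step 10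
Reactants: 15 tetranorlabdadiene; 16 3-bromofuran-2(5H)-one
Product: 18 17-[(tert-butyldimethylsilyl)oxy]labda-6,13-dien-16,15-olide (5α-H; 8α-H; 9α-H; 10β-CH3), via B-alkyl-9-BBN adduct 17 (not isolated)
Conditions: 9-BBN-H (1.5 equiv), THF, rt → 40 °C; then 16, PdCl2(dppf) (5 mol %), AsPh3 (5 mol %), Cs2CO3, DMF–H2O, rt
Reagents that add atoms: none
Why: Hydroboration followed by B-alkyl Suzuki–Miyaura coupling, in which 9-BBN-H adds anti-Markovnikov to the monosubstituted alkene and leaves the hindered ring alkene alone, and the primary alkylborane is transferred to the α-bromoenoate carbon after oxidative addition to zerovalent palladium, forming C12–C13 at room temperature.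

Step 11
Reactants: 18 silyloxy labdadienolide
Product: 19 6α,7α-epoxy-17-[(tert-butyldimethylsilyl)oxy]labd-13-en-16,15-olide
Conditions: mCPBA, CH2Cl2, 0 °C
Reagents that add atoms: 3-chloroperoxybenzoic acid, OOC(=O)c1cccc(Cl)c1
Why: Prilezhaev epoxidation, in which the peracid takes the only electron-rich alkene (the butenolide is electron-poor) and approaches from the α face because the axial 4β- and 10β-methyl groups and the pseudoaxial 8β-silyloxymethyl group close the β face, which sets C6 and C7 with both C–O bonds α.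

Step 12
Reactants: 19 silyloxy epoxide
Product: 20 6α,7α-epoxy-17-hydroxylabd-13-en-16,15-olide
Conditions: Et3N·3HF, MeCN, rt
Reagents that add atoms: none
Why: Fluoride-induced cleavage of the primary silyl ether with a nearly neutral HF source spares both the epoxide and the base-sensitive butenolide.

Step 13
Reactants: 20 epoxy alcohol
Product: 22 6α-hydroxy-17-oxolabda-7,13-dien-16,15-olide, via epoxy aldehyde 21 (not isolated)
Conditions: Dess–Martin periodinane (1.1 equiv), NaHCO3, CH2Cl2, 0 °C; aq. Na2S2O3 wash; crude 21, Et3N (0.5 equiv), CH2Cl2, 0 °C → rt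
Reagents that add atoms: none
Why: Dess–Martin oxidation followed by base-induced E1cB opening of the β,γ-epoxy aldehyde, in which loss of the acidic C8 proton expels the C7–O bond, so that the alkene ends at C7=C8 in conjugation, the oxygen stays on C6 with its α configuration untouched, and the C8 stereocentre is erased.

Step 14
Reactants: 22 hydroxy enal; 23 tigloyl chloride
Product: 24 6α-[(E)-2-methylbut-2-enoyloxy]-17-oxolabda-7,13-dien-16,15-olide
Conditions: 23, pyridine, 4-(dimethylamino)pyridine (0.2 equiv), CH2Cl2, 0 °C → rt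
Reagents that add atoms: none
Why: Nucleophile-catalysed acylation through an acylpyridinium ion esterifies the equatorial allylic 6α-alcohol with retention at C6, the weak base avoids a vinylketene path, and the tiglate is the stable alkene isomer, so its (E) geometry holds.

Step 15
Reactants: 24 tigloyloxy enal
Product: 25 (1R,4S,4aS,8aR)-5,5,8a-trimethyl-4-{[(E)-2-methylbut-2-enoyl]oxy}-1-[2-(2-oxo-2,5-dihydrofuran-3-yl)ethyl]-1,4,4a,5,6,7,8,8a-octahydronaphthalene-2-carboxylic acid (6α-tigloyloxylabda-7,13-dien-16,15-olid-17-oic acid; CNP0245290.2)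
Conditions: NaClO2, NaH2PO4, 2-methylbut-2-ene, t-BuOH–H2O, rt
Reagents that add atoms: sodium chlorite, [Na+].[O-]Cl=O
Why: Pinnick oxidation converts the enal into the conjugated acid under buffered conditions that leave both esters, the electron-poor alkenes and all stereocentres alone, the scavenger alkene removing the hypochlorous acid.

Compound list
1 | isobutyronitrile | CC(C)C#N | starting material
2 | (5-chloropent-1-yn-1-yl)trimethylsilane | C[Si](C)(C)C#CCCCCl | starting material
3 | 2,2-dimethyl-7-(trimethylsilyl)hept-6-ynenitrile | C[Si](C)(C)C#CCCCC(C)(C)C#N | intermediate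
4 | 2,2-dimethylhept-6-ynenitrile | C#CCCCC(C)(C)C#N | intermediate
5 | 2,2-dimethylhept-6-ynal | C#CCCCC(C)(C)C=O | intermediate
6 | triethyl 4-phosphonocrotonate | CCOC(=O)/C=C/CP(=O)(OCC)OCC | starting material
7 | ethyl (2E,4E)-6,6-dimethylundeca-2,4-dien-10-ynoate | CCOC(=O)/C=C/C=C/C(C)(C)CCCC#C | intermediate
8 | (2E,4E)-6,6-dimethylundeca-2,4-dien-10-yn-1-ol | OC/C=C/C=C/C(C)(C)CCCC#C | intermediate
9 | tert-butyl{[(2E,4E)-6,6-dimethylundeca-2,4-dien-10-yn-1-yl]oxy}dimethylsilane | C#CCCCC(C)(C)/C=C/C=C/CO[Si](C)(C)C(C)(C)C | intermediate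
10 | dimethyl{(1E,7E,9E)-11-[(tert-butyldimethylsilyl)oxy]-2,6,6-trimethylundeca-1,7,9-trien-1-yl}alane | C[Al](C)/C=C(\C)CCCC(C)(C)/C=C/C=C/CO[Si](C)(C)C(C)(C)C | intermediate
11 | lithium butyl(dimethyl){(1E,7E,9E)-11-[(tert-butyldimethylsilyl)oxy]-2,6,6-trimethylundeca-1,7,9-trien-1-yl}alanate | [Li+].CCCC[Al-](C)(C)/C=C(\C)CCCC(C)(C)/C=C/C=C/CO[Si](C)(C)C(C)(C)C | intermediate
12 | (2E,8E,10E)-12-[(tert-butyldimethylsilyl)oxy]-3,7,7-trimethyldodeca-2,8,10-trien-1-ol | OC/C=C(\C)CCCC(C)(C)/C=C/C=C/CO[Si](C)(C)C(C)(C)C | intermediate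
13 | (2E,8E,10E)-12-[(tert-butyldimethylsilyl)oxy]-3,7,7-trimethyldodeca-2,8,10-trienal | O=C/C=C(\C)CCCC(C)(C)/C=C/C=C/CO[Si](C)(C)C(C)(C)C | intermediate
14 | trans-fused C6=C7 octalin, 9β-CHO, 8β-CH2OTBS, 5α-H, 10β-CH3 | C1=C[C@H](CO[Si](C)(C)C(C)(C)C)[C@H](C=O)[C@@]2(C)CCCC(C)(C)[C@H]12 | intermediate
15 | 17-[(tert-butyldimethylsilyl)oxy]-13,14,15,16-tetranorlabda-6,11-diene | C1=C[C@H](CO[Si](C)(C)C(C)(C)C)[C@H](C=C)[C@@]2(C)CCCC(C)(C)[C@H]12 | intermediate
16 | 3-bromofuran-2(5H)-one | O=C1OCC=C1Br | starting material
17 | C12 B-alkyl-9-borabicyclo[3.3.1]nonane derived from 15 | C1=C[C@H](CO[Si](C)(C)C(C)(C)C)[C@H](CCB3C4CCCC3CCC4)[C@@]2(C)CCCC(C)(C)[C@H]12 | intermediate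
18 | 17-[(tert-butyldimethylsilyl)oxy]labda-6,13-dien-16,15-olide | C1=C[C@H](CO[Si](C)(C)C(C)(C)C)[C@H](CCC3=CCOC3=O)[C@@]2(C)CCCC(C)(C)[C@H]12 | intermediate
19 | 6α,7α-epoxy-17-[(tert-butyldimethylsilyl)oxy]labd-13-en-16,15-olide | O1[C@H]2[C@@H]1[C@H](CO[Si](C)(C)C(C)(C)C)[C@H](CCC3=CCOC3=O)[C@@]3(C)CCCC(C)(C)[C@H]23 | intermediate
20 | 6α,7α-epoxy-17-hydroxylabd-13-en-16,15-olide | O1[C@H]2[C@@H]1[C@H](CO)[C@H](CCC3=CCOC3=O)[C@@]3(C)CCCC(C)(C)[C@H]23 | intermediate
21 | 6α,7α-epoxy-17-oxolabd-13-en-16,15-olide | O1[C@H]2[C@@H]1[C@H](C=O)[C@H](CCC3=CCOC3=O)[C@@]3(C)CCCC(C)(C)[C@H]23 | intermediate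
22 | 6α-hydroxy-17-oxolabda-7,13-dien-16,15-olide | O[C@H]1C=C(C=O)[C@H](CCC2=CCOC2=O)[C@@]2(C)CCCC(C)(C)[C@H]12 | intermediate
23 | tigloyl chloride, (E)-2-methylbut-2-enoyl chloride | C/C=C(\C)C(=O)Cl | starting material
24 | 6α-tigloyloxy-17-oxolabda-7,13-dien-16,15-olide | C/C=C(\C)C(=O)O[C@H]1C=C(C=O)[C@H](CCC2=CCOC2=O)[C@@]2(C)CCCC(C)(C)[C@H]12 | intermediate
25 | 6α-tigloyloxylabda-7,13-dien-16,15-olid-17-oic acid (CNP0245290.2) | C/C=C(\C)C(=O)O[C@H]1C=C(C(=O)O)[C@H](CCC2=CCOC2=O)[C@@]2(C)CCCC(C)(C)[C@H]12 | target

Total step count: 15. Longest linear sequence: 15 steps (from 1 and 2 to 25).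

Steps most likely to fail

1. Step 8.
- **What may go wrong:** The cycloaddition may be sluggish, because the leading bond joins a fully substituted carbon to a carbon next to a quaternary centre. The strong acid may strip the silyl ether or oligomerise the diene. Endo or facial control may be weak with a β,β-disubstituted enal.
- **Fallback:** It replaces catalyst control by a covalently bound auxiliary at the acid oxidation level, sets out from alkyne 9 and returns at 14. Alanate 11 is generated as in step 6 and quenched with CO2 in place of formaldehyde to give the trienoic acid F1. Activation with pivaloyl chloride/Et3N and acylation of (S)-4-benzyloxazolidin-2-one (LiCl, THF) give the N-trienoyl imide F2. Me2AlCl (1.5 equiv, CH2Cl2, −30 → 0 °C) chelates both carbonyl groups, locks the s-cis enoyl conformer and lets the benzyl group cover the Re face of C9. The same endo cycloaddition on the Si face then gives the octalin imide F3. This aluminium-promoted, auxiliary-directed cyclisation of trienimides is established chemistry. LiBH4/MeOH in Et2O releases the auxiliary and the C11 alcohol F4, and Dess–Martin oxidation gives 14.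

2. Step 10.
- **What may go wrong:** Base may open or oligomerise the bromobutenolide before it couples. Transmetalation of the alkylborane may be slow, and protodeboronation may compete.
- **Fallback:** It builds the butenolide by enolate alkylation and sulfoxide elimination, sets out from 15 and returns at 18. Hydroboration with 9-BBN-H and oxidation with NaBO3 give the primary C12 alcohol F5, and I2/PPh3/imidazole gives the C12 iodide F6. The lithium enolate of 3-(phenylsulfanyl)dihydrofuran-2(3H)-one (LiN(i-Pr)2, THF–DMPU) is alkylated with it to the α-sulfanyl lactone F7, whose C13 epimers are of no consequence. One equivalent of mCPBA at −78 °C gives the sulfoxide F8, since sulfur is oxidised faster than the ring alkene. Thermal syn-elimination in refluxing toluene over CaCO3 gives 18.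

3. Step 6.
- **What may go wrong:** The aluminium Lewis acid may ionise the dienylic silyl ether, the diene may be carbometalated in competition, or the alanate may capture formaldehyde incompletely.
- **Fallback:** It replaces carbometalation by hydroxyl-directed hydroalumination and cuprate methylation, sets out from 9 and returns at 12. n-BuLi followed by (CH2O)n gives the propargylic alcohol F9. trans-Hydroalumination with NaAlH2(OCH2CH2OMe)2 and iodinolysis give the (Z)-3-iodoallylic alcohol F10. Me2CuLi (Et2O, 0 °C) then replaces iodine by methyl with retention, which gives the same (E)-alkene in 12.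

Further compounds
F1 | step 8 | (2E,8E,10E)-12-[(tert-butyldimethylsilyl)oxy]-3,7,7-trimethyldodeca-2,8,10-trienoic acid | OC(=O)/C=C(\C)CCCC(C)(C)/C=C/C=C/CO[Si](C)(C)C(C)(C)C
F2 | step 8 | (S)-4-benzyl-3-{(2E,8E,10E)-12-[(tert-butyldimethylsilyl)oxy]-3,7,7-trimethyldodeca-2,8,10-trienoyl}oxazolidin-2-one | O=C1OC[C@H](Cc2ccccc2)N1C(=O)/C=C(\C)CCCC(C)(C)/C=C/C=C/CO[Si](C)(C)C(C)(C)C
F3 | step 8 | octalin imide, 14 with the 9β-formyl group replaced by the 9β-[(S)-4-benzyl-2-oxooxazolidin-3-yl]carbonyl group | C1=C[C@H](CO[Si](C)(C)C(C)(C)C)[C@H](C(=O)N3[C@@H](Cc4ccccc4)COC3=O)[C@@]2(C)CCCC(C)(C)[C@H]12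
F4 | step 8 | C11 alcohol, 14 with the 9β-formyl group reduced to 9β-CH2OH | C1=C[C@H](CO[Si](C)(C)C(C)(C)C)[C@H](CO)[C@@]2(C)CCCC(C)(C)[C@H]12
F5 | step 10 | 17-[(tert-butyldimethylsilyl)oxy]-13,14,15,16-tetranorlabd-6-en-12-ol | C1=C[C@H](CO[Si](C)(C)C(C)(C)C)[C@H](CCO)[C@@]2(C)CCCC(C)(C)[C@H]12
F6 | step 10 | 12-iodo-17-[(tert-butyldimethylsilyl)oxy]-13,14,15,16-tetranorlabd-6-ene | C1=C[C@H](CO[Si](C)(C)C(C)(C)C)[C@H](CCI)[C@@]2(C)CCCC(C)(C)[C@H]12
F7 | step 10 | 13-(phenylsulfanyl)-17-[(tert-butyldimethylsilyl)oxy]labd-6-en-16,15-olide (C13 epimers) | C1=C[C@H](CO[Si](C)(C)C(C)(C)C)[C@H](CCC3(Sc4ccccc4)CCOC3=O)[C@@]2(C)CCCC(C)(C)[C@H]12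
F8 | step 10 | 13-(phenylsulfinyl)-17-[(tert-butyldimethylsilyl)oxy]labd-6-en-16,15-olide (epimers at C13 and sulfur) | C1=C[C@H](CO[Si](C)(C)C(C)(C)C)[C@H](CCC3(S(=O)c4ccccc4)CCOC3=O)[C@@]2(C)CCCC(C)(C)[C@H]12
F9 | step 6 | (8E,10E)-12-[(tert-butyldimethylsilyl)oxy]-7,7-dimethyldodeca-8,10-dien-2-yn-1-ol | OCC#CCCCC(C)(C)/C=C/C=C/CO[Si](C)(C)C(C)(C)C
F10 | step 6 | (2Z,8E,10E)-12-[(tert-butyldimethylsilyl)oxy]-3-iodo-7,7-dimethyldodeca-2,8,10-trien-1-ol | OC/C=C(\I)CCCC(C)(C)/C=C/C=C/CO[Si](C)(C)C(C)(C)C
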